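**Retrosynthetic overview**

- Target 26 comes from bis-silyl ether 25 by desilylation. The C4 hydroxymethyl group comes from a Stille coupling of tetronic acid triflate 23 with stannane 24, and the butenolide ring (O1, C2, C3, C4, C5) from a Dieckmann closure of the O-acetyl alpha-hydroxy ester 21.
- Hydroxy ester 19 comes from a one-flask union of homoallylic Grignard reagent 14, propargyl alcohol 15 and methyl (S)-glycidate 16. The chain CH2 bonds to the alkyne C2, and the alkyne C3 bonds to the epoxide CH2.
- Grignard reagent 14 comes from alkyne 8 by methylalumination and oxirane opening (this sets the E methyl olefin), then bromination and magnesium insertion. Alkyne 8 comes from dihydro-beta-ionone 1 by ring oxidation, CBS reduction and enol phosphate elimination.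
- The strategy rests on the trisubstituted olefin C(CH2OH)=CH whose hydroxymethyl group lies cis to the CH2 that leads to C5 of the butenolide ring. This O-C-C=C array is the magnesium chelate of a carbometalated propargyl alcohol, and the neighbouring CH2-CH(O) is a terminal epoxide opened at its CH2.
- Ring order: the cyclohexene ring is bought with 1. The butenolide is the only ring formed and is closed in step 14.

Key step: step 11

Remark on the chemistry: the target is read as S at the ring carbinol, S at C5 of the butenolide, E at the methyl-bearing olefin and Z at the hydroxymethyl-bearing olefin. "Ring C4" of the cyclohexene means the carbon next to the methyl-bearing olefinic carbon. TBS stands for tert-butyldimethylsilyl.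

**Route**

Step 1
Reactants: 1 dihydro-beta-ionone
Product: 2 2-methyl-2-[2-(2,6,6-trimethylcyclohex-1-en-1-yl)ethyl]-1,3-dioxolane
Conditions: ethylene glycol, p-TsOH (cat.), benzene, reflux, Dean-Stark trap
Reagents that add atoms: ethylene glycol, OCCO
Why: Acid-catalysed ketalisation with azeotropic removal of water should mask the methyl ketone against the later hydride reduction, and the tetrasubstituted ring olefin is inert to the catalytic acid.

Step 2
Reactants: 2 ketal
Product: 3 2,4,4-trimethyl-3-[2-(2-methyl-1,3-dioxolan-2-yl)ethyl]cyclohex-2-en-1-one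
Conditions: Rh2(cap)4 (cap = caprolactamate, 1 mol%), t-BuOOH (70% aq.), K2CO3, CH2Cl2, rt
Reagents that add atoms: tert-butyl hydroperoxide, CC(C)(C)OO
Why: Rh-catalysed allylic C-H oxidation with tert-butyl hydroperoxide should act at ring C4, the only ring allylic CH2 and the least hindered allylic C-H (the chain allylic CH2 is flanked by the gem-dimethyl carbon), and oxygenation at that secondary terminus gives the conjugated enone while the ketal survives the carbonate-buffered medium.

Step 3
Reactants: 3 ring enone
Product: 4 (1S)-2,4,4-trimethyl-3-[2-(2-methyl-1,3-dioxolan-2-yl)ethyl]cyclohex-2-en-1-ol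
Conditions: (R)-2-methyl-CBS-oxazaborolidine [(3aR)-1-methyl-3,3-diphenyltetrahydro-1H,3H-pyrrolo[1,2-c][1,3,2]oxazaborole] (20 mol%), BH3·SMe2, THF, -20 °C; MeOH, then aq. NH4Cl
Reagents that add atoms: none
Why: Corey-Bakshi-Shibata reduction is 1,2-selective, and with the methyl-substituted alkenyl carbon as the large group and the ring CH2 as the small group the (R)-catalyst should deliver hydride to the face that gives the S carbinol (mirror image of the acetophenone case).

Step 4
Reactants: 4 (S)-allylic alcohol
Product: 5 tert-butyldimethylsilyl ether of 4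
Conditions: TBSCl, imidazole, DMF, rt to 40 °C
Reagents that add atoms: tert-butyldimethylsilyl chloride, CC(C)(C)[Si](C)(C)Cl
Why: Imidazole-promoted silylation of the secondary allylic alcohol is standard and avoids silyl triflates, which could open the dioxolane.

Step 5
Reactants: 5 silyl ether ketal
Product: 6 4-[(3S)-3-(tert-butyldimethylsilyloxy)-2,6,6-trimethylcyclohex-1-en-1-yl]butan-2-one
Conditions: pyridinium p-toluenesulfonate (cat.), acetone/H2O, 50 °C
Reagents that add atoms: water, O
Why: Mild acid hydrolysis of the dioxolane should free the methyl ketone while the secondary TBS ether, which tolerates pyridinium tosylate, stays in place.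

Step 6
Reactants: 6 methyl ketone
Product: 7 4-[(3S)-3-(tert-butyldimethylsilyloxy)-2,6,6-trimethylcyclohex-1-en-1-yl]but-1-en-2-yl diethyl phosphate
Conditions: LiN(i-Pr)2, THF, -78 °C; ClP(O)(OEt)2, -78 °C to rt
Reagents that add atoms: diethyl chlorophosphate, CCOP(=O)(Cl)OCC
Why: Kinetic deprotonation by the hindered amide at -78 °C should take place at the methyl group, and O-phosphorylation of the lithium enolate gives the terminal enol phosphate.

Step 7
Reactants: 7 enol phosphate
Product: 8 tert-butyl{[(1S)-3-(but-3-yn-1-yl)-2,4,4-trimethylcyclohex-2-en-1-yl]oxy}dimethylsilane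
Conditions: LiN(i-Pr)2 (2.5 equiv), THF, -78 °C to rt; aq. NH4Cl
Reagents that add atoms: none
Why: Base-induced beta-elimination of diethyl phosphate from the 1-alken-2-yl phosphate gives the lithium acetylide, protonated on work-up, which is the standard conversion of a methyl ketone into a terminal alkyne.

Step 8
Reactants: 8 terminal alkyne, 9 oxirane
Product: 12 (3E)-6-[(3S)-3-(tert-butyldimethylsilyloxy)-2,6,6-trimethylcyclohex-1-en-1-yl]-4-methylhex-3-en-1-ol, via alkenyldimethylalane 10 (not isolated), via lithium alkenylalanate 11 (not isolated)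
Conditions: Me3Al, Cp2ZrCl2 (25 mol%), CH2Cl2, 0 °C to rt; volatiles removed; n-BuLi, hexane/THF, -78 to 0 °C; oxirane, 0 °C to rt; aq. Rochelle salt
Reagents that add atoms: trimethylaluminium, C[Al](C)C
Why: Negishi Zr-catalysed methylalumination is a syn addition that puts methyl on the internal alkyne carbon and aluminium on the terminal one, and the alanate formed with n-BuLi should open oxirane with retention at the alkenyl carbon, so the E olefin is fixed.

Step 9
Reactants: 12 homoallylic alcohol
Product: 13 tert-butyl{[(1S)-3-[(3E)-6-bromo-3-methylhex-3-en-1-yl]-2,4,4-trimethylcyclohex-2-en-1-yl]oxy}dimethylsilane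
Conditions: CBr4, PPh3, 2,6-lutidine (cat.), CH2Cl2, 0 °C
Reagents that add atoms: carbon tetrabromide, BrC(Br)(Br)Br
Why: The Appel reaction converts the primary alcohol into the bromide under near-neutral conditions that leave the allylic silyl ether and both olefins untouched.

Step 10
Reactants: 13 homoallylic bromide
Product: 14 [(3E)-6-[(3S)-3-(tert-butyldimethylsilyloxy)-2,6,6-trimethylcyclohex-1-en-1-yl]-4-methylhex-3-en-1-yl]magnesium bromide (titrated THF solution, used directly)
Conditions: Mg turnings (activated with a trace of 1,2-dibromoethane), THF, rt to 40 °C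
Reagents that add atoms: magnesium, [Mg]
Why: Magnesium insertion into the primary C-Br bond gives the Grignard reagent, and the homoallyl to cyclopropylcarbinyl rearrangement is not expected because it would place magnesium on a tertiary carbon.

Step 11
Reactants: 14 homoallylic Grignard reagent, 15 propargyl alcohol, 16 methyl (2S)-oxirane-2-carboxylate
Product: 19 methyl (2S,4Z,8E)-2-hydroxy-5-(hydroxymethyl)-9-methyl-11-[(3S)-3-(tert-butyldimethylsilyloxy)-2,6,6-trimethylcyclohex-1-en-1-yl]undeca-4,8-dienoate, via bromomagnesium propargyl alkoxide 17 (not isolated), via chelated alkenylmagnesium 18 (not isolated)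
Conditions: 15 (1.3 equiv), MeMgBr (1.3 equiv), THF, 0 °C; then 14 (1.0 equiv), CuI (10 mol%), -10 °C to rt; then CuI (10 mol%), 16 (1.5 equiv), -40 to -10 °C; aq. NH4Cl, 0 °C
Reagents that add atoms: none
Why: Proposed new method: the magnesium alkoxide 17 should steer the CuI-catalysed addition of the primary alkylmagnesium 14 across the alkyne so that the alkyl group bonds to C2 and magnesium to C3 from the opposite face, giving the five-membered O-Mg-C=C chelate 18; transmetalation to an alkenylcopper species and SN2 attack on the CH2 of glycidate 16 should then form the alkenyl-CH2 bond with retention at the alkenyl carbon. The closest known reaction types are the Cu-catalysed anti-carbomagnesiation of propargyl alcohol with capture of the chelated alkenylmagnesium by iodine, CO2 or allylic halides, and the Cu-catalysed opening of glycidic esters at the CH2 carbon by alkenyl Grignard reagents; joining the two in one flask with an epoxide as the trap is the untested part. No ring is closed. No stereocentre is created: the carbinol carbon is C2 of the (S)-glycidate, which does not react and keeps its descriptor, and the Z geometry of the hydroxymethyl olefin is dictated by the chelate and kept by retentive capture. The step needs regioselective and anti addition across the alkyne (both from alkoxide chelation), opening at the unsubstituted epoxide carbon (sterics and the soft copper nucleophile) and attack on the epoxide in preference to the ester (low temperature and the modest basicity of the chelated alkenyl species); the Grignard reagent carries only a silyl ether and unactivated olefins, so nothing else competes for the alkyne.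

Step 12
Reactants: 19 diol ester
Product: 20 methyl (2S,4Z,8E)-5-[(tert-butyldimethylsilyloxy)methyl]-2-hydroxy-9-methyl-11-[(3S)-3-(tert-butyldimethylsilyloxy)-2,6,6-trimethylcyclohex-1-en-1-yl]undeca-4,8-dienoate
Conditions: TBSCl (1.05 equiv), imidazole, CH2Cl2, -20 to 0 °C
Reagents that add atoms: tert-butyldimethylsilyl chloride, CC(C)(C)[Si](C)(C)Cl
Why: The primary allylic alcohol should be silylated far faster than the hindered, electron-poor secondary alpha-hydroxy ester, so one equivalent of silyl chloride is expected to be selective.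

Step 13
Reactants: 20 alpha-hydroxy ester
Product: 21 methyl (2S,4Z,8E)-2-acetoxy-5-[(tert-butyldimethylsilyloxy)methyl]-9-methyl-11-[(3S)-3-(tert-butyldimethylsilyloxy)-2,6,6-trimethylcyclohex-1-en-1-yl]undeca-4,8-dienoate
Conditions: Ac2O, pyridine, DMAP (cat.), CH2Cl2, 0 °C to rt
Reagents that add atoms: acetic anhydride, CC(=O)OC(C)=O
Why: DMAP-catalysed acetylation of the remaining secondary alcohol installs the two carbons that become C2 and C3 of the lactone without touching the stereocentre.

Step 14
Reactants: 21 acetoxy ester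
Product: 22 (5S)-5-[(2Z,6E)-3-[(tert-butyldimethylsilyloxy)methyl]-7-methyl-9-[(3S)-3-(tert-butyldimethylsilyloxy)-2,6,6-trimethylcyclohex-1-en-1-yl]nona-2,6-dien-1-yl]-4-hydroxyfuran-2(5H)-one
Conditions: LiN(SiMe3)2 (3 equiv), THF, -78 to -30 °C; cold 0.5 M HCl to pH 3
Reagents that add atoms: none
Why: In this Dieckmann condensation the amide base should deprotonate the acetate methyl kinetically, the enolate closes the ring by 5-exo-trig attack on the methyl ester with loss of methoxide, and the product is held as the tetronate anion, which shields C5 from deprotonation so that its S configuration is retained.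

Step 15
Reactants: 22 tetronic acid
Product: 23 (2S)-2-[(2Z,6E)-3-[(tert-butyldimethylsilyloxy)methyl]-7-methyl-9-[(3S)-3-(tert-butyldimethylsilyloxy)-2,6,6-trimethylcyclohex-1-en-1-yl]nona-2,6-dien-1-yl]-5-oxo-2,5-dihydrofuran-3-yl trifluoromethanesulfonate
Conditions: Tf2O, i-Pr2NEt, CH2Cl2, -78 °C
Reagents that add atoms: trifluoromethanesulfonic anhydride, O=S(=O)(OS(=O)(=O)C(F)(F)F)C(F)(F)F
Why: O-Sulfonylation of the vinylogous acid at the C4 enol oxygen is the usual activation of tetronic acids and gives an electron-poor vinyl triflate ready for oxidative addition.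

Step 16
Reactants: 23 enol triflate, 24 (tributylstannyl)methanol
Product: 25 (5S)-5-[(2Z,6E)-3-[(tert-butyldimethylsilyloxy)methyl]-7-methyl-9-[(3S)-3-(tert-butyldimethylsilyloxy)-2,6,6-trimethylcyclohex-1-en-1-yl]nona-2,6-dien-1-yl]-4-(hydroxymethyl)furan-2(5H)-one
Conditions: Pd(PPh3)4 (10 mol%), LiCl (3 equiv), 1,4-dioxane, 80 °C
Reagents that add atoms: none
Why: In this Stille coupling palladium should insert into the vinyl C-OTf bond, chloride-assisted transmetalation transfers the hydroxymethyl group from tin in preference to butyl, and reductive elimination forms the C4-CH2OH bond without touching C5.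

Step 17
Reactants: 25 bis-silyl ether
Product: 26 (5S)-4-(hydroxymethyl)-5-[(2Z,6E)-3-(hydroxymethyl)-9-[(3S)-3-hydroxy-2,6,6-trimethylcyclohex-1-en-1-yl]-7-methylnona-2,6-dien-1-yl]furan-2(5H)-one (CNP0330392.1)
Conditions: HF·pyridine, pyridine, THF, 0 °C to rt
Reagents that add atoms: none
Why: Pyridine-buffered hydrogen fluoride should cleave both silyl ethers while avoiding the basic conditions that could epimerise C5 of the butenolide and the strong acid that could ionise the ring allylic carbinol.

**Compound list**

1 | dihydro-beta-ionone, 4-(2,6,6-trimethylcyclohex-1-en-1-yl)butan-2-one | CC1=C(CCC(C)=O)C(C)(C)CCC1 | starting material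
2 | 2-methyl-2-[2-(2,6,6-trimethylcyclohex-1-en-1-yl)ethyl]-1,3-dioxolane | CC1=C(CCC2(C)OCCO2)C(C)(C)CCC1 | intermediate
3 | 2,4,4-trimethyl-3-[2-(2-methyl-1,3-dioxolan-2-yl)ethyl]cyclohex-2-en-1-one | CC1=C(CCC2(C)OCCO2)C(C)(C)CCC1=O | intermediate
4 | (1S)-2,4,4-trimethyl-3-[2-(2-methyl-1,3-dioxolan-2-yl)ethyl]cyclohex-2-en-1-ol | CC1=C(CCC2(C)OCCO2)C(C)(C)CC[C@@H]1O | intermediate
5 | tert-butyldimethylsilyl ether of 4 | CC1=C(CCC2(C)OCCO2)C(C)(C)CC[C@@H]1O[Si](C)(C)C(C)(C)C | intermediate
6 | 4-[(3S)-3-(tert-butyldimethylsilyloxy)-2,6,6-trimethylcyclohex-1-en-1-yl]butan-2-one | CC1=C(CCC(C)=O)C(C)(C)CC[C@@H]1O[Si](C)(C)C(C)(C)C | intermediate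
7 | 4-[(3S)-3-(tert-butyldimethylsilyloxy)-2,6,6-trimethylcyclohex-1-en-1-yl]but-1-en-2-yl diethyl phosphate | CC1=C(CCC(=C)OP(=O)(OCC)OCC)C(C)(C)CC[C@@H]1O[Si](C)(C)C(C)(C)C | intermediate
8 | tert-butyl{[(1S)-3-(but-3-yn-1-yl)-2,4,4-trimethylcyclohex-2-en-1-yl]oxy}dimethylsilane | CC1=C(CCC#C)C(C)(C)CC[C@@H]1O[Si](C)(C)C(C)(C)C | intermediate
9 | oxirane | C1CO1 | starting material
10 | (E)-alkenyldimethylalane from methylalumination of 8 (aluminium on the terminal carbon, cis to the new methyl) | CC1=C(CC/C(C)=C/[Al](C)C)C(C)(C)CC[C@@H]1O[Si](C)(C)C(C)(C)C | intermediate (not isolated)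
11 | lithium (E)-alkenyl(butyl)dimethylalanate | [Li+].CC1=C(CC/C(C)=C/[Al-](C)(C)CCCC)C(C)(C)CC[C@@H]1O[Si](C)(C)C(C)(C)C | intermediate (not isolated)
12 | (3E)-6-[(3S)-3-(tert-butyldimethylsilyloxy)-2,6,6-trimethylcyclohex-1-en-1-yl]-4-methylhex-3-en-1-ol | CC1=C(CC/C(C)=C/CCO)C(C)(C)CC[C@@H]1O[Si](C)(C)C(C)(C)C | intermediate
13 | tert-butyl{[(1S)-3-[(3E)-6-bromo-3-methylhex-3-en-1-yl]-2,4,4-trimethylcyclohex-2-en-1-yl]oxy}dimethylsilane | CC1=C(CC/C(C)=C/CCBr)C(C)(C)CC[C@@H]1O[Si](C)(C)C(C)(C)C | intermediate
14 | homoallylic Grignard reagent from 13 | CC1=C(CC/C(C)=C/CC[Mg]Br)C(C)(C)CC[C@@H]1O[Si](C)(C)C(C)(C)C | intermediate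
15 | propargyl alcohol (prop-2-yn-1-ol) | C#CCO | starting material
16 | methyl (2S)-oxirane-2-carboxylate (methyl (S)-glycidate) | COC(=O)[C@@H]1CO1 | starting material
17 | bromomagnesium prop-2-yn-1-olate | C#CCO[Mg]Br | intermediate (not isolated)
18 | chelated alkenylmagnesium: 2,5-dihydro-1,2-oxamagnesole carrying the chain at C4 | CC1=C(CC/C(C)=C/CCC2=C[Mg]OC2)C(C)(C)CC[C@@H]1O[Si](C)(C)C(C)(C)C | intermediate (not isolated)
19 | methyl (2S,4Z,8E)-2-hydroxy-5-(hydroxymethyl)-9-methyl-11-[(3S)-3-(tert-butyldimethylsilyloxy)-2,6,6-trimethylcyclohex-1-en-1-yl]undeca-4,8-dienoate | CC1=C(CC/C(C)=C/CC/C(=C/C[C@H](O)C(=O)OC)CO)C(C)(C)CC[C@@H]1O[Si](C)(C)C(C)(C)C | intermediate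
20 | primary TBS ether of 19 | CC1=C(CC/C(C)=C/CC/C(=C/C[C@H](O)C(=O)OC)CO[Si](C)(C)C(C)(C)C)C(C)(C)CC[C@@H]1O[Si](C)(C)C(C)(C)C | intermediate
21 | C2 acetate of 20 | CC1=C(CC/C(C)=C/CC/C(=C/C[C@H](OC(C)=O)C(=O)OC)CO[Si](C)(C)C(C)(C)C)C(C)(C)CC[C@@H]1O[Si](C)(C)C(C)(C)C | intermediate
22 | (5S)-5-substituted 4-hydroxyfuran-2(5H)-one (tetronic acid) | CC1=C(CC/C(C)=C/CC/C(=C/C[C@@H]2OC(=O)C=C2O)CO[Si](C)(C)C(C)(C)C)C(C)(C)CC[C@@H]1O[Si](C)(C)C(C)(C)C | intermediate
23 | C4 enol triflate of 22 | CC1=C(CC/C(C)=C/CC/C(=C/C[C@@H]2OC(=O)C=C2OS(=O)(=O)C(F)(F)F)CO[Si](C)(C)C(C)(C)C)C(C)(C)CC[C@@H]1O[Si](C)(C)C(C)(C)C | intermediate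
24 | (tributylstannyl)methanol | OC[Sn](CCCC)(CCCC)CCCC | starting material
25 | bis-TBS ether of the target | CC1=C(CC/C(C)=C/CC/C(=C/C[C@@H]2OC(=O)C=C2CO)CO[Si](C)(C)C(C)(C)C)C(C)(C)CC[C@@H]1O[Si](C)(C)C(C)(C)C | intermediate
26 | CNP0330392.1 | CC1=C(CC/C(C)=C/CC/C(=C/C[C@@H]2OC(=O)C=C2CO)CO)C(C)(C)CC[C@@H]1O | target

**Step count and risks**

Total step count: 17. Longest linear sequence: 17 steps (1 to 26); all other components are bought.

Steps most likely to fail:

1. Step 11 (proposed new method). Several processes could undermine it: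
   - the Grignard reagent may deprotonate the acetylenic C-H instead of adding;
   - the chelated alkenylmagnesium may be captured only slowly by the epoxide;
   - the organometallic may attack the ester carbonyl, or magnesium bromide may open the epoxide;
   - the primary magnesium alkoxide may transesterify onto the methyl ester.

   The fallback separates the two bond formations into known reactions. It sets out from Grignard reagent 14 and propargyl alcohol 15. The established Cu-catalysed carbomagnesiation, quenched with iodine, should give the (Z)-iodo allylic alcohol F1 with iodine cis to the hydroxymethyl group. Silylation (TBSCl, imidazole) gives the silyl ether F2. Lithium-iodine exchange (t-BuLi, Et2O, -78 °C) gives the alkenyllithium F3, and MgBr2·OEt2 converts it into the alkenylmagnesium bromide F4. This opens glycidate 16 at its CH2 carbon under CuI catalysis at -40 °C, which is the known reaction of alkenyl Grignard reagents with glycidic esters. The fallback comes back to the route at compound 20, so step 12 is no longer needed.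

2. Step 16. Transfer of the sp3 hydroxymethyl group from tin is slow, so hydrolysis or reduction of the sensitive tetronate triflate and butyl transfer may outrun the coupling. The fallback sets out from triflate 23. A Pd-catalysed reductive carbonylation (CO, Bu3SnH added slowly, Pd(PPh3)4, LiCl, THF, 50 °C) should give the 4-formylbutenolide F5. Luche reduction (NaBH4, CeCl3·7H2O, MeOH, -78 °C) reduces the aldehyde in preference to the lactone, and the fallback comes back at compound 25.

3. Step 2. Hydrogen abstraction may be unselective among the ring CH2, the chain allylic CH2 and the ring methyl, and over-oxidation is possible. The fallback sets out from ketal 2 and avoids both the enone and the CBS step: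
   - Wohl-Ziegler bromination (N-bromosuccinimide, NaHCO3, PhCF3, light) should give the ring allylic bromide F6.
   - Displacement with KOAc and 18-crown-6 in MeCN gives the racemic acetate F7.
   - Methanolysis (K2CO3, MeOH) gives the racemic allylic alcohol F8.
   - Lipase-catalysed acylation (Burkholderia cepacia lipase, vinyl acetate, MTBE) is expected to acylate the R enantiomer to the (R)-acetate F9 and leave the S alcohol.

   The fallback comes back at compound 4.

Further compounds
F1 | step 11 | (2Z,6E)-2-(iodomethylidene) allylic alcohol: (Z)-3-iodo-2-substituted prop-2-en-1-ol carrying the chain of 14 at C2 | CC1=C(CC/C(C)=C/CC/C(=C/I)CO)C(C)(C)CC[C@@H]1O[Si](C)(C)C(C)(C)C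
F2 | step 11 | tert-butyldimethylsilyl ether of F1 | CC1=C(CC/C(C)=C/CC/C(=C/I)CO[Si](C)(C)C(C)(C)C)C(C)(C)CC[C@@H]1O[Si](C)(C)C(C)(C)C
F3 | step 11 | (Z)-alkenyllithium from F2 | CC1=C(CC/C(C)=C/CC/C(=C/[Li])CO[Si](C)(C)C(C)(C)C)C(C)(C)CC[C@@H]1O[Si](C)(C)C(C)(C)C
F4 | step 11 | (Z)-alkenylmagnesium bromide from F3 | CC1=C(CC/C(C)=C/CC/C(=C/[Mg]Br)CO[Si](C)(C)C(C)(C)C)C(C)(C)CC[C@@H]1O[Si](C)(C)C(C)(C)C
F5 | step 16 | (2S)-2-substituted 5-oxo-2,5-dihydrofuran-3-carbaldehyde (4-formylbutenolide, bis-TBS ether) | CC1=C(CC/C(C)=C/CC/C(=C/C[C@@H]2OC(=O)C=C2C=O)CO[Si](C)(C)C(C)(C)C)C(C)(C)CC[C@@H]1O[Si](C)(C)C(C)(C)C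
F6 | step 2 | racemic 2-[2-(3-bromo-2,6,6-trimethylcyclohex-1-en-1-yl)ethyl]-2-methyl-1,3-dioxolane | CC1=C(CCC2(C)OCCO2)C(C)(C)CCC1Br
F7 | step 2 | racemic 2,4,4-trimethyl-3-[2-(2-methyl-1,3-dioxolan-2-yl)ethyl]cyclohex-2-en-1-yl acetate | CC1=C(CCC2(C)OCCO2)C(C)(C)CCC1OC(C)=O
F8 | step 2 | racemic 2,4,4-trimethyl-3-[2-(2-methyl-1,3-dioxolan-2-yl)ethyl]cyclohex-2-en-1-ol | CC1=C(CCC2(C)OCCO2)C(C)(C)CCC1O
F9 | step 2 | (1R)-2,4,4-trimethyl-3-[2-(2-methyl-1,3-dioxolan-2-yl)ethyl]cyclohex-2-en-1-yl acetate | CC1=C(CCC2(C)OCCO2)C(C)(C)CC[C@H]1OC(C)=O
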